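The readings were computed with constants of no real substance; the scatter is artificial.

Turn the question round and ask what the readings would have to show for the target to stop rising from elm to birch.

| flask | substrate | coupling partner | remark | time |
|---|---|---|---|---|
| eta | 0.013 M | 3 M | run made earlier |  |
| delta | 1.4 M | 3 M | run made earlier |  |
| elm | 0.012 M | 3.00 M |  | 4.0 min |
| ash | 0.040 M | 3.00 M |  | 4.0 min |
| maple | 0.12 M | 3.00 M |  | 4.0 min |
| alder | 0.30 M | 3.00 M |  | 4.0 min |
| birch | 1.0 M | 3.00 M |  | 4.0 min |

- eta (time / s: target / %, substrate / %): 10.0: 0, 85.0; 15.0: 0, 77.8; 20.0: 0.8, 72.1; 30.0: 0, 61.9; 50.0: 0, 45.1; 80.0: 3.5, 29.4; 120: 8.3, 18.8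
- delta (time / s: target / %, substrate / %): 10.0: 0.3, 84.9; 20.0: 0.3, 71.7; 30.0: 0, 62.4; 50.0: 0.2, 46.8; 80.0: 2.7, 32.1; 90.0: 4.6, 27.9; 120: 6.5, 20.3

(readings scatter by 0.5 percentage points)

- "hardly changes" means that all values lie within two and a half points (for a concentration: within two and a half percent of the largest)
- a reading of substrate is of its free form alone

1. [target] at the end for elm, ash, maple, alder, birch, in this order
2. the shape of the row from first to last (falls all the way / rises, then falls / hardly changes / falls, then rises / rises all the way)

I wrote the target of a flask as its charge times f, the fraction of that charge present as target, so a row turns where f falls as fast as the charge rises. Birch held a factor 83.3 more charge than elm, and a flat row needed f to lie lower by that same factor. I read f from the last target readings of eta and delta, at 120 s, because those runs span a wider range of charge than the row: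

order = 1 + ln(6.5% / 8.3%) / ln(1.4 M / 0.013 M) = 0.948

I called this the charge order, the percent change of the target per percent of charge, an apparent reaction order in substrate; a flat row stands at 0. Across those runs f lost a factor of 1.28, far less than the row's 83.3. That factor is a reading, with a scatter of 0.5 percentage points on both its terms. The substrate readings at that time were 18.8% in eta and 20.3% in delta. Birch's charge lay below delta's. But 4.0 min is twice the time of the last reading, so I carried the order forward in time on trust, and committed to a rising row.

The forecast held that “Yield is therefore nearly independent of concentration”, and gave 0.003 M, 0.01 M, 0.029 M, 0.07 M and 0.21 M: rises all the way.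

The flask gave 0.00306 M, 0.0102 M, 0.0305 M, 0.0753 M and 0.240 M: rises all the way.

substrate → intermediate A (k = 0.00860 s⁻¹); intermediate A → side product (k = 5.10 × 10⁻⁴ s⁻¹); coupling partner + intermediate A ⇌ intermediate C (K = 1.90 M⁻¹, k = 0.00440 M⁻¹ s⁻¹); intermediate C → target (k = 0.00730 s⁻¹); substrate + coupling partner ⇌ intermediate B (K = 0.790 M⁻¹, k = 0.00270 M⁻¹ s⁻¹) At 4.00 min, target stood at 25.5% of the charge in elm and 24.0% in birch. Starting from alder's 25.1%, the charge order reckons birch at 23.6% of its charge, and the local order at birch stood at 0.93.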